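The runs are simulated with made-up constants; noise was put on by code.

The target forms when first nucleophile catches the intermediate that substrate gives by itself, so your yield per charge depends on who catches that intermediate.

| flask | substrate | first nucleophile | second nucleophile | remark | time |
|---|---|---|---|---|---|
| south-west | 0.20 M | 0.50 M | 0.20 M | run made earlier |  |
| east | 0.10 M | 0.50 M | 0.20 M | run made earlier |  |
| north | 0.40 M | 0.50 M | 0.20 M | run made earlier |  |
| west | 0.20 M | 1 M | 0.20 M | run made earlier |  |
| eta | 0.20 M | 0.500 M | 0.200 M | everything together in a closed stirred flask, run for 50 min | 50 min |
| delta | 0.20 M | 0.500 M | 0.200 M | one stirred flow tank at steady state, fed with the mixture as stated, mean residence time 50 min |  |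
| zeta | 0.20 M | 0.500 M | 0.200 M (fed, over 25.0 min) | all but second nucleophile at the start; second nucleophile goes in evenly over 25.0 min, the run ends at 50 min | 50 min |
| beta | 0.20 M (fed, over 25.0 min) | 0.500 M | 0.200 M | all but substrate at the start; substrate goes in evenly over 25.0 min, the run ends at 50 min | 50 min |

- south-west (time / min: target / %, substrate / %): 8.00: 38, 24; 15.0: 53, 10; 20.0: 60, 0; 30.0: 64, 0; 40.0: 67, 1; 50.0: 67, 2
- east (time / min: target / %, substrate / %): 3.00: 11, 56; 5.00: 23, 42; 8.00: 39, 23; 12.0: 51, 14; 15.0: 55, 6; 25.0: 65, 0; 40.0: 69, 1
- north (time / min: target / %, substrate / %): 6.00: 26, 37; 12.0: 46, 12; 15.0: 54, 5; 25.0: 63, 2; 30.0: 63, 5; 40.0: 64, 0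
- west (time / min: target / %, substrate / %): 8.00: 53, 26; 15.0: 74, 6; 25.0: 80, 5; 30.0: 82, 2; 40.0: 82, 0

(each reading ± 2 percentage points)

- the stated concentrations are those of everything mixed, before any reaction; amounts are the same in each set-up
- what may be going on: second nucleophile + intermediate -> other capture product; first nucleophile -> decomposed reagent; first nucleophile + intermediate -> target; substrate -> intermediate
- the feed brings no volume worth counting
- the earlier runs were made in a closed, stirred flask

* order of the set-ups by the amount of target at the outlet or at the end, in percent of the substrate put in, highest first (eta / delta / zeta / beta)
* amount of target at the outlet or at the end, in percent of the substrate put in, eta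
* amount of target at the outlet or at the end, in percent of the substrate put in, delta
* amount of target at the outlet or at the end, in percent of the substrate put in, zeta
* amount of target at the outlet or at the end, in percent of the substrate put in, beta

Build the flask up. With substrate going to intermediate and first nucleophile as the sole catcher, the yield runs to 100 percent. The clock comes from the south-west run, with 24% substrate left at 8.00 min, which reads as 0.178 min⁻¹; the east run, at half the charge, shows 23% at that time.

Add second nucleophile. On the south-west charges, equal capture constants (a selectivity factor of one, the zero of the scale) send 71.4% to the target. This is the capture share: first nucleophile concentration over the sum of both nucleophile concentrations, taken as they stand when the intermediate is caught. The south-west reading of 67% sits a little under it, and the west reading of 82% compares with 83.3%.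

Add the rest, decomposition and the nucleophiles used in capture, and the concentrations move during a run: the north reading of 64% lies below the east reading of 69%.

My reckoning: eta repeats south-west, near 67%. For zeta I take second nucleophile at half its charge as a rough mean during the dose, which gives a share of 83.3%. Delta, by my reckoning, leaves 10.1% of its substrate unconverted, which puts it at 64.2% on the share from the charges, leaving out the intermediate that goes out uncaught and any loss of first nucleophile. I place zeta first and eta second, and leave beta and delta open below eta.

The forecast says zeta > eta > beta > delta, with eta 67%, delta 51%, zeta 81% and beta 63%, lower than mine for delta, and holds that in beta “late intermediate meets decayed first nucleophile”.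

The flasks give zeta > eta > beta > delta: eta 66.4%, delta 45.9%, zeta 79.8%, beta 55.8%. The rank stands, while delta lies 5.1 percentage points and beta 7.2 points under the forecast.

    second nucleophile + intermediate → other capture product (k = 0.00860 M⁻¹ s⁻¹)
    first nucleophile → decomposed reagent (k = 4.80 × 10⁻⁴ s⁻¹)
    first nucleophile + intermediate → target (k = 0.00920 M⁻¹ s⁻¹)
    substrate → intermediate (k = 0.00290 s⁻¹)

In delta, substrate stood at 0.0206 M and first nucleophile at 0.167 M, a third of its charge, throughout the steady state, which with the second nucleophile left after 33.9% other capture product puts the capture share at 55.9% against 71.4% on the charges. In beta, substrate peaked at 0.0454 M while first nucleophile, with a half-life of 24 min by decomposition alone, fell from 0.500 M, and the capture split ended at 58.0% target, with 40.4% other capture product and 3.44% intermediate still standing.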